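**Plan**

1. Retrosynthesis: C13=CH2 and the C18 ketone go back to C13=O and C18–OH. Ring D and the E-lactone are cut at C12–C18 and C14–C17, giving a tricyclic C13-keto C15-ester whose ester alcohol is an (R)-lactic-acid-derived masked keto-aldehyde. Rings A, B and C are cut at C4–C5, C9–C10 and C8–C14, giving an open-chain (E,E)-diene.
2. Enabling feature: ring A (C1, C2, C19, C4, C5, C10) is not a terpenoid ring. C4 carries the lactone oxygen and lies γ to the C3 carbonyl, so the bridging lactone (C2–C3–O–C4–C19) is the lactone of a γ-keto acid. Its C4 acyloxycarbenium ion sits five bonds from C5 of a trisubstituted alkene, so the lactone can initiate the polyene cascade itself.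
3. Forward: dioxinone + geranyl bromide → enal; anti-aldol with a pent-4-ynoyl imide → γ-alkynoic acid → γ-methylene lactone. One cationic operation then closes ring A (as a bridge on the lactone), ring B and ring C. Acylketene esterification/aldol closes the E-lactone and a silyl-Mukaiyama aldol closes ring D; methylenation, oxidation and desilylation finish.
4. Stereochemistry: C1 and C2 come from the auxiliary-controlled anti-aldol. C4, C5, C10, C9 and C8 are relayed from C2 through the chair–chair–chair cascade. C16 comes from (R)-lactate. C14, C17 and C12 follow from axial attack on ring C and the constraints of the bicyclo[3.2.1]octane.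

Key step: step 9

Remarks:
- Locants used throughout (steroid-like): C1 = CH(OH); C2; C3 = A-lactone C=O; C4 = C(Me)–O; C5; C6; C7; C8 (Me); C9; C10 (Me); C11; C12 (Me); C13 (=CH2); C14; C15 = E-lactone C=O; C16 = CH(Me)–O; C17 = C–OH; C18 = ketone; C19 = CH2 between C2 and C4.
- Assumption: the Mg-catalysed anti-aldol adds the aldehyde to the enolate face anti to the benzyl group of the chelated Z-enolate; the (R)-auxiliary is chosen on that basis.
- C12 (until step 14), C4 of 15 and C18 of 28–30 are epimer mixtures that converge later; their SMILES carry no descriptor at those atoms.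

**Route**

Step 1
Reactants: 1 2,2,6-trimethyl-4H-1,3-dioxin-4-one; 2 geranyl bromide
Product: 3 6-[(3E)-4,8-dimethylnona-3,7-dien-1-yl]-2,2-dimethyl-4H-1,3-dioxin-4-one
Conditions: LDA, THF/DMPU, −78 °C; then 2, −78 → −40 °C
Reagents that add atoms: none
Why: γ-alkylation of the lithium dienolate of the dioxinone (vinylogous enolate alkylation, SN2 at the primary allylic bromide) should join C11 to the masked β-keto acid; no stereocentre is formed.

Step 2
Reactants: 3 geranylated dioxinone
Product: 4 6-[(4E)-5,9-dimethyldeca-4,8-dien-2-yl]-2,2-dimethyl-4H-1,3-dioxin-4-one (racemic at the future C12)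
Conditions: LDA, THF/DMPU, −78 °C; MeI
Reagents that add atoms: iodomethane, CI
Why: a second γ-deprotonation/alkylation of the dioxinone dienolate should install the C12 methyl; C12 is left racemic because it is epimerised and reset in steps 13–14.

Step 3
Reactants: 4 methylated dioxinone
Product: 6 (2E,6E)-9-(2,2-dimethyl-4-oxo-4H-1,3-dioxin-6-yl)-2,6-dimethyldeca-2,6-dienal, via allylic alcohol 5 (not isolated)
Conditions: SeO2 (cat.), t-BuOOH, CH2Cl2, 0 °C → rt; then MnO2, CH2Cl2, rt
Reagents that add atoms: tert-butyl hydroperoxide, CC(C)(C)OO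
Why: SeO2 allylic oxidation (ene/[2,3] sequence) should select the (E)-methyl of the terminal isopropylidene group, and MnO2 oxidises the allylic alcohol to the (E)-enal that becomes C1.

Step 4
Reactants: 7 (R)-4-benzyloxazolidin-2-one; 8 pent-4-ynoyl chloride
Product: 9 (R)-4-benzyl-3-(pent-4-ynoyl)oxazolidin-2-one
Conditions: Et3N, DMAP (cat.), CH2Cl2, 0 °C → rt
Reagents that add atoms: none
Why: standard N-acylation of the oxazolidinone auxiliary; the alkyne is the latent C4 ketone carbon and its methyl.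

Step 5
Reactants: 6 enal; 9 N-acyl oxazolidinone
Product: 11 (R)-4-benzyl-3-[(2S,3R,4E,8E)-11-(2,2-dimethyl-4-oxo-4H-1,3-dioxin-6-yl)-3-hydroxy-4,8-dimethyl-2-(prop-2-yn-1-yl)dodeca-4,8-dienoyl]oxazolidin-2-one, via O-TMS aldolate 10 (not isolated)
Conditions: MgCl2 (20 mol %), Et3N, TMSCl, EtOAc, rt; then TFA (cat.), MeOH
Reagents that add atoms: none
Why: Evans magnesium-catalysed anti-aldol of the chelated Z-enolate with a non-enolisable enal should give the 2,3-anti adduct; the auxiliary sets C2 (S) and the anti transition state sets C1 (R), with C3–C2 and C1–O destined to be trans-diaxial in ring A.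

Step 6
Reactants: 11 aldol adduct
Product: 12 3-O-TBS ether of 11 (C1–OTBS)
Conditions: TBSOTf, 2,6-lutidine, CH2Cl2, −78 → 0 °C
Reagents that add atoms: tert-butyldimethylsilyl triflate, CC(C)(C)[Si](C)(C)OS(=O)(=O)C(F)(F)F
Why: silylation of the β-hydroxy imide blocks retro-aldol and gives a non-participating group at C1 for the cationic step.

Step 7
Reactants: 12 silylated imide
Product: 13 (2S,3R,4E,8E)-3-(tert-butyldimethylsilyloxy)-11-(2,2-dimethyl-4-oxo-4H-1,3-dioxin-6-yl)-4,8-dimethyl-2-(prop-2-yn-1-yl)dodeca-4,8-dienoic acid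
Conditions: LiOH, H2O2, THF/H2O, 0 °C; Na2SO3; aq. HCl to pH 3
Reagents that add atoms: hydrogen peroxide (as LiOOH), OO
Why: hydroperoxide cleaves the exocyclic imide carbonyl selectively at 0 °C without epimerising C2; the dioxinone needs heat to open and should survive.

Step 8
Reactants: 13 γ-alkynoic acid
Product: 14 (3S)-3-[(1R,2E,6E)-1-(tert-butyldimethylsilyloxy)-9-(2,2-dimethyl-4-oxo-4H-1,3-dioxin-6-yl)-2,6-dimethyldeca-2,6-dien-1-yl]-5-methylidenedihydrofuran-2(3H)-one
Conditions: AuCl (5 mol %), K2CO3 (10 mol %), MeCN, rt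
Reagents that add atoms: none
Why: gold-catalysed 5-exo-dig cycloisomerisation of a γ-alkynoic acid gives the γ-methylene lactone, which already contains the A-ring lactone (C2, C3, O, C4, C19).

Step 9
Reactants: 14 γ-methylene lactone
Product: 17 tetracyclic lactone–dioxinone (rings A, B, C closed; β-face 2,4-bridging γ-lactone; 1α-OTBS; 5α-H; 8β-Me; 9α-H; 10β-Me; C13=C14 fused to the 2,2-dimethyl-1,3-dioxin-4-one; C12 epimers), via chlorolactone 15 (not isolated), via acyloxycarbenium ion 16 (not isolated)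
Conditions: HCl (1 equiv, Et2O), CH2Cl2 (high dilution), −78 °C; then SnCl4, −78 → −40 °C; aq. NaHCO3
Reagents that add atoms: none
Why: Proposed new method: HCl adds to the enol lactone in the Markovnikov sense and SnCl4 abstracts chloride; the cyclic acyloxycarbenium ion 16 is then attacked at C4 by C5 of the 5,10-alkene, the C10 cation by C9 of the 8,9-alkene and the C8 cation by C14 of the dioxinone, and loss of H-14 restores the dioxinone, the closest known reaction types being acetal- and N-acyliminium-initiated, β-keto-ester-terminated cation–olefin polycyclisations (Johnson type), Friedel–Crafts alkylations with lactone-derived acyloxycarbenium ions and dioxinone-terminated Prins cyclisations. Ring A closes 6-endo as a three-carbon bridge across C2 and C4 of the preformed lactone (giving the 6-oxabicyclo[3.2.1]octan-7-one), ring B 6-endo onto the second E-alkene and ring C 6-endo onto the dioxinone C13=C14 bond. The C2 stereocentre decides the lactone face from which the chain reaches C4 and so sets C4; C5 and C10 follow from antiperiplanar addition across the first E-alkene and C9 and C8 from the second (chair–chair–chair, trans-anti-trans), while C12 stays a mixture. The step needs the chair in which C3 and the C1–O bond are trans-diaxial: the lactone tether allows no other (an open-chain ester would prefer the diequatorial chair and the wrong relative configuration), and in it the equatorial C1–H bond is orthogonal to the empty orbital at C10, which disfavours a semipinacol hydride shift. C- rather than O-termination is secured because the enol oxygen of the terminator is tied up in the dioxinone ketal.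

Step 10
Reactants: 18 methyl (R)-lactate
Product: 19 methyl (R)-2-(tert-butyldimethylsilyloxy)propanoate
Conditions: TBSCl, imidazole, DMF, rt
Reagents that add atoms: tert-butyldimethylsilyl chloride, CC(C)(C)[Si](C)(C)Cl
Why: routine silylation protects the C16 hydroxyl for the acylation in step 11.

Step 11
Reactants: 19 silyl lactate; 20 1,3-dithiane
Product: 21 (R)-2-(tert-butyldimethylsilyloxy)-1-(1,3-dithian-2-yl)propan-1-one
Conditions: 20, n-BuLi (2.1 equiv each), THF, −30 °C; then 19, −78 → −20 °C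
Reagents that add atoms: none
Why: Corey–Seebach acylation of 2-lithio-1,3-dithiane by the ester; the second equivalent deprotonates the acidic 2-acyl-dithiane, which stops over-addition and shields C16 from enolisation.

Step 12
Reactants: 21 acyl dithiane
Product: 22 (R)-1-(1,3-dithian-2-yl)-2-hydroxypropan-1-one
Conditions: aq. HF, MeCN, 0 °C
Reagents that add atoms: none
Why: acidic (non-basic) desilylation frees the C16 hydroxyl without racemising the α-hydroxy ketone.

Step 13
Reactants: 17 tetracyclic dioxinone; 22 hydroxy ketone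
Product: 25 C14–C17 aldol adduct (E-lactone closed; 17-OH; 17-(1,3-dithian-2-yl); C13 ketone; C12 epimers), via acylketene 23 (not isolated), via β-keto ester 24 (not isolated)
Conditions: toluene, 110 °C (−acetone); then DBU (20 mol %), rt
Reagents that add atoms: none
Why: thermal retro-[4+2] of the dioxinone gives an acylketene that the alcohol of 22 traps (retention at C16); DBU then drives a reversible intramolecular aldol (5-exo-trig) in which the C14 enolate adds axially, anti to the axial C8 methyl, and equilibration should place the bulky dithianyl group on the C13 side, setting C14 and C17 (17-OH toward C9).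

Step 14
Reactants: 25 aldol adduct
Product: 28 13-oxo-17,18-bis(trimethylsilyloxy) pentacycle (ring D closed; C18 epimers), via hydroxy aldehyde 26 (not isolated), via enol silane 27 (not isolated)
Conditions: MeI, CaCO3, MeCN/H2O, 40 °C; then TMSOTf, Et3N, CH2Cl2, −78 → 0 °C
Reagents that add atoms: water, O; trimethylsilyl triflate, C[Si](C)(C)OS(=O)(=O)C(F)(F)F
Why: alkylative dithiane hydrolysis unmasks C18 as the aldehyde; TMSOTf/Et3N silylates the 17-OH, forms the only possible enol silane (C12=C13, which erases the C12 mixture) and triggers an intramolecular Mukaiyama aldol (5-exo-trig) that can close ring D only diaxially, fixing C12 with the methyl equatorial.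

Step 15
Reactants: 28 bis-TMS ketone
Product: 30 13-methylidene-17,18-diol (1-OTBS retained; C18 epimers), via bis-TMS alkene 29 (not isolated)
Conditions: Zn, CH2Br2, TiCl4, THF/CH2Cl2, 0 °C → rt; then HCl (cat.), MeOH, 0 °C
Reagents that add atoms: dibromomethane, C(Br)Br
Why: Lombardo methylenation is non-basic and ketone-selective over lactones, and C13=O is the only ketone present and is non-enolisable; brief acidic methanolysis removes the two TMS ethers but not the hindered axial TBS ether.

Step 16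
Reactants: 30 diol
Product: 31 1-O-TBS-brasilianoid F
Conditions: Dess–Martin periodinane, NaHCO3, CH2Cl2, rt
Reagents that add atoms: none
Why: Dess–Martin oxidation converts the secondary C18 alcohol of the sec/tert 1,2-diol into the ketone and leaves the tertiary 17-OH, the alkene and the silyl-protected C1 alcohol untouched.

Step 17
Reactants: 31 silyl ether
Product: 32 brasilianoid F
Conditions: HF·pyridine, THF, 0 °C → rt
Reagents that add atoms: none
Why: fluoride-mediated desilylation under mildly acidic conditions avoids the retro-aldol and lactone opening that basic reagents could cause in the α-ketol/β-hydroxy-lactone array.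

**Compound list**

1 | 2,2,6-trimethyl-4H-1,3-dioxin-4-one | CC1=CC(=O)OC(C)(C)O1 | starting material
2 | geranyl bromide | CC(C)=CCC/C(C)=C/CBr | starting material
3 | 6-[(3E)-4,8-dimethylnona-3,7-dien-1-yl]-2,2-dimethyl-4H-1,3-dioxin-4-one | CC(C)=CCC/C(C)=C/CCC1=CC(=O)OC(C)(C)O1 | intermediate
4 | 6-[(4E)-5,9-dimethyldeca-4,8-dien-2-yl]-2,2-dimethyl-4H-1,3-dioxin-4-one (racemic) | CC(C)=CCC/C(C)=C/CC(C)C1=CC(=O)OC(C)(C)O1 | intermediate
5 | (2E,6E)-allylic alcohol corresponding to 6 | OC/C(C)=C/CC/C(C)=C/CC(C)C1=CC(=O)OC(C)(C)O1 | intermediate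
6 | (2E,6E)-9-(2,2-dimethyl-4-oxo-4H-1,3-dioxin-6-yl)-2,6-dimethyldeca-2,6-dienal | O=C/C(C)=C/CC/C(C)=C/CC(C)C1=CC(=O)OC(C)(C)O1 | intermediate
7 | (R)-4-benzyloxazolidin-2-one | O=C1N[C@H](Cc2ccccc2)CO1 | starting material
8 | pent-4-ynoyl chloride | C#CCCC(=O)Cl | starting material
9 | (R)-4-benzyl-3-(pent-4-ynoyl)oxazolidin-2-one | C#CCCC(=O)N1[C@H](Cc2ccccc2)COC1=O | intermediate
10 | O-TMS ether of aldol adduct 11 | C#CC[C@H](C(=O)N1[C@H](Cc2ccccc2)COC1=O)[C@@H](O[Si](C)(C)C)/C(C)=C/CC/C(C)=C/CC(C)C1=CC(=O)OC(C)(C)O1 | intermediate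
11 | anti-aldol adduct (C2 S, C1 R) | C#CC[C@H](C(=O)N1[C@H](Cc2ccccc2)COC1=O)[C@@H](O)/C(C)=C/CC/C(C)=C/CC(C)C1=CC(=O)OC(C)(C)O1 | intermediate
12 | O-TBS ether of 11 | C#CC[C@H](C(=O)N1[C@H](Cc2ccccc2)COC1=O)[C@@H](O[Si](C)(C)C(C)(C)C)/C(C)=C/CC/C(C)=C/CC(C)C1=CC(=O)OC(C)(C)O1 | intermediate
13 | (2S,3R,4E,8E)-3-(TBSO)-11-(dioxinonyl)-4,8-dimethyl-2-(prop-2-yn-1-yl)dodeca-4,8-dienoic acid | C#CC[C@H](C(=O)O)[C@@H](O[Si](C)(C)C(C)(C)C)/C(C)=C/CC/C(C)=C/CC(C)C1=CC(=O)OC(C)(C)O1 | intermediate
14 | γ-methylene lactone (3S, side chain 1R) | C=C1C[C@@H]([C@@H](O[Si](C)(C)C(C)(C)C)/C(C)=C/CC/C(C)=C/CC(C)C2=CC(=O)OC(C)(C)O2)C(=O)O1 | intermediate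
15 | 5-chloro-5-methyl lactone (C4 epimers) | CC1(Cl)C[C@@H]([C@@H](O[Si](C)(C)C(C)(C)C)/C(C)=C/CC/C(C)=C/CC(C)C2=CC(=O)OC(C)(C)O2)C(=O)O1 | intermediate
16 | cyclic acyloxycarbenium ion (cation at C4) | C[C+]1C[C@@H]([C@@H](O[Si](C)(C)C(C)(C)C)/C(C)=C/CC/C(C)=C/CC(C)C2=CC(=O)OC(C)(C)O2)C(=O)O1 | intermediate
17 | tetracyclic lactone–dioxinone (rings A–C, bridged A-lactone, 1α-OTBS, C12 epimers) | CC1C[C@H]2[C@]3(C)[C@H](O[Si](C)(C)C(C)(C)C)[C@@H]4C[C@@](C)(OC4=O)[C@H]3CC[C@]2(C)C2=C1OC(C)(C)OC2=O | intermediate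
18 | methyl (R)-lactate | C[C@@H](O)C(=O)OC | starting material
19 | methyl (R)-2-(tert-butyldimethylsilyloxy)propanoate | C[C@@H](O[Si](C)(C)C(C)(C)C)C(=O)OC | intermediate
20 | 1,3-dithiane | C1CSCSC1 | starting material
21 | (R)-2-(tert-butyldimethylsilyloxy)-1-(1,3-dithian-2-yl)propan-1-one | C[C@@H](O[Si](C)(C)C(C)(C)C)C(=O)C1SCCCS1 | intermediate
22 | (R)-1-(1,3-dithian-2-yl)-2-hydroxypropan-1-one | C[C@@H](O)C(=O)C1SCCCS1 | intermediate
23 | acylketene (C14=C15=O, C13=O) | CC1C[C@H]2[C@]3(C)[C@H](O[Si](C)(C)C(C)(C)C)[C@@H]4C[C@@](C)(OC4=O)[C@H]3CC[C@]2(C)C(=C=O)C1=O | intermediate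
24 | tricyclic β-keto ester of 22 (C14–H, C12 epimers) | CC1C[C@H]2[C@]3(C)[C@H](O[Si](C)(C)C(C)(C)C)[C@@H]4C[C@@](C)(OC4=O)[C@H]3CC[C@]2(C)C(C1=O)C(=O)O[C@H](C)C(=O)C1SCCCS1 | intermediate
25 | C14–C17 aldol adduct (E-lactone closed, 17-OH, 17-dithianyl) | CC1C[C@H]2[C@]3(C)[C@H](O[Si](C)(C)C(C)(C)C)[C@@H]4C[C@@](C)(OC4=O)[C@H]3CC[C@]2(C)[C@]2(C1=O)C(=O)O[C@H](C)[C@@]2(O)C1SCCCS1 | intermediate
26 | 17-hydroxy-17-formyl compound (C18 aldehyde) | CC1C[C@H]2[C@]3(C)[C@H](O[Si](C)(C)C(C)(C)C)[C@@H]4C[C@@](C)(OC4=O)[C@H]3CC[C@]2(C)[C@]2(C1=O)C(=O)O[C@H](C)[C@@]2(O)C=O | intermediate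
27 | C12=C13 enol silane, 17-OTMS aldehyde | CC=1C[C@H]2[C@]3(C)[C@H](O[Si](C)(C)C(C)(C)C)[C@@H]4C[C@@](C)(OC4=O)[C@H]3CC[C@]2(C)[C@]2(C=1O[Si](C)(C)C)C(=O)O[C@H](C)[C@@]2(O[Si](C)(C)C)C=O | intermediate
28 | 13-oxo-17,18-bis(OTMS) pentacycle (ring D closed, C18 epimers) | O=C1[C@@]2(C)C[C@H]3[C@]4(C)[C@H](O[Si](C)(C)C(C)(C)C)[C@@H]5C[C@@](C)(OC5=O)[C@H]4CC[C@]3(C)[C@@]13C(=O)O[C@H](C)[C@@]3(O[Si](C)(C)C)C2O[Si](C)(C)C | intermediate
29 | 13-methylidene-17,18-bis(OTMS) pentacycle | C=C1[C@@]2(C)C[C@H]3[C@]4(C)[C@H](O[Si](C)(C)C(C)(C)C)[C@@H]5C[C@@](C)(OC5=O)[C@H]4CC[C@]3(C)[C@@]13C(=O)O[C@H](C)[C@@]3(O[Si](C)(C)C)C2O[Si](C)(C)C | intermediate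
30 | 13-methylidene-17,18-diol (1-OTBS) | C=C1[C@@]2(C)C[C@H]3[C@]4(C)[C@H](O[Si](C)(C)C(C)(C)C)[C@@H]5C[C@@](C)(OC5=O)[C@H]4CC[C@]3(C)[C@@]13C(=O)O[C@H](C)[C@@]3(O)C2O | intermediate
31 | 1-O-TBS-brasilianoid F | C=C1[C@@]2(C)C[C@H]3[C@]4(C)[C@H](O[Si](C)(C)C(C)(C)C)[C@@H]5C[C@@](C)(OC5=O)[C@H]4CC[C@]3(C)[C@@]13C(=O)O[C@H](C)[C@@]3(O)C2=O | intermediate
32 | brasilianoid F | C=C1[C@@]2(C)C[C@H]3[C@]4(C)[C@H](O)[C@@H]5C[C@@](C)(OC5=O)[C@H]4CC[C@]3(C)[C@@]13C(=O)O[C@H](C)[C@@]3(O)C2=O | target

**Step count and risk**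

Total steps: 17. Longest linear sequence: 13 (steps 1–3, 5–9, 13–17).

Steps most likely to fail:

1. Step 9 (Proposed new method). The cation relay may be cut short: the acyloxycarbenium ion may lose a proton back to the enol lactone or open to the acylium ion, or the C10 cation may be quenched before rings B and C close. Fallback, from 12 back to 17: reductive removal of the auxiliary (LiBH4, wet Et2O, 0 °C) should give the primary alcohol F1. Gold-catalysed cycloisomerisation of the alkynol in MeOH with PPTS should give the 2-methoxy-2-methyltetrahydrofuran F2. SnCl4 (CH2Cl2, −78 °C) ionises this ordinary cyclic ketal to an alkoxy-oxocarbenium ion, the classical acetal-type initiator, with the same five-membered tether; the polycyclisation should then give the ether-bridged tetracycle F3. Ruthenium tetroxide oxidation (RuCl3 cat., NaIO4) of the ether CH2 (C3) to the lactone returns to 17.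

2. Step 13. The first aldol may stay on the side of the open β-keto ester, or settle on the C17 epimer whose acyl group points away from C12; base may also epimerise C16. Fallback, from 17 back to 28, with the bond order reversed so that C17 is set by ring strain alone: methanolysis of 17 (MeOH, toluene, 110 °C) gives the methyl β-keto ester F4. Hydrolysis of the dithiane of 21 (MeI, CaCO3, aq. MeCN) gives the keto aldehyde (R)-3-(tert-butyldimethylsilyloxy)-2-oxobutanal F5. The β-keto ester dianion of F4 (LDA, 2.2 equiv, THF, −78 °C) adds through its γ-carbon C12 (axial attack) to the aldehyde of F5, and on warming the remaining C14 enolate closes ring D onto the C17 ketone to give the ring-D diol methyl ester F6. Buffered HF·pyridine frees the C16 hydroxyl, which lactonises onto C15 (CSA cat.) to give the keto diol lactone F7. TMSOTf/Et3N then gives 28.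

3. Step 15. The bridging C13 ketone is flanked by two quaternary carbons and an axial methyl, so the titanium–methylene reagent may fail to reach it. Fallback, from 28 back to 29: addition of the small organocerium reagent from Me3SiCH2MgCl/CeCl3 (THF, −78 °C; ketone-selective over the lactones) should give the β-hydroxysilane F8. Peterson elimination (KH, THF) gives 29, which is carried on as in step 15.

**Further compounds**

F1 | step 9 | primary alcohol from reductive cleavage of 12 (C3 = CH2OH) | C#CC[C@H](CO)[C@@H](O[Si](C)(C)C(C)(C)C)/C(C)=C/CC/C(C)=C/CC(C)C1=CC(=O)OC(C)(C)O1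
F2 | step 9 | 2-methoxy-2-methyltetrahydrofuran analogue of 15 (C4 epimers) | COC1(C)C[C@@H]([C@@H](O[Si](C)(C)C(C)(C)C)/C(C)=C/CC/C(C)=C/CC(C)C2=CC(=O)OC(C)(C)O2)CO1
F3 | step 9 | ether-bridged analogue of 17 (C3 = CH2) | CC1C[C@H]2[C@]3(C)[C@H](O[Si](C)(C)C(C)(C)C)[C@@H]4C[C@@](C)(OC4)[C@H]3CC[C@]2(C)C2=C1OC(C)(C)OC2=O
F4 | step 13 | tricyclic methyl β-keto ester | CC1C[C@H]2[C@]3(C)[C@H](O[Si](C)(C)C(C)(C)C)[C@@H]4C[C@@](C)(OC4=O)[C@H]3CC[C@]2(C)C(C1=O)C(=O)OC
F5 | step 13 | (R)-3-(tert-butyldimethylsilyloxy)-2-oxobutanal | C[C@@H](O[Si](C)(C)C(C)(C)C)C(=O)C=O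
F6 | step 13 | ring-D diol methyl ester (C15 ester open, 16-OTBS) | O=C1[C@@]2(C)C[C@H]3[C@]4(C)[C@H](O[Si](C)(C)C(C)(C)C)[C@@H]5C[C@@](C)(OC5=O)[C@H]4CC[C@]3(C)[C@]1(C(=O)OC)[C@@](O)([C@@H](C)O[Si](C)(C)C(C)(C)C)C2O
F7 | step 13 | 13-oxo-17,18-diol pentacycle (free diol of 28) | O=C1[C@@]2(C)C[C@H]3[C@]4(C)[C@H](O[Si](C)(C)C(C)(C)C)[C@@H]5C[C@@](C)(OC5=O)[C@H]4CC[C@]3(C)[C@@]13C(=O)O[C@H](C)[C@@]3(O)C2O
F8 | step 15 | 13-hydroxy-13-(trimethylsilylmethyl) adduct of 28 | C[Si](C)(C)CC1(O)[C@@]2(C)C[C@H]3[C@]4(C)[C@H](O[Si](C)(C)C(C)(C)C)[C@@H]5C[C@@](C)(OC5=O)[C@H]4CC[C@]3(C)[C@@]13C(=O)O[C@H](C)[C@@]3(O[Si](C)(C)C)C2O[Si](C)(C)C
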